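**Plan** (hydroazulene locants: C1 = carbinol carbon with i‑Pr, C2, C3, C3a = methyl-bearing fusion carbon, C4 = angelate carbon, C5=C6(CH3), C7, C8 = anisate carbon, C8a = fusion CH)

1. Retrosynthesis: remove both esters; C8–OH from a C8 ketone; the C5=C6 alkene and H‑8a from a temporary C5–O–C8a ether bridge; C4–O from C4–B; C6–CH3 from conjugate addition/dehydrogenation.
2. C3a–C8a and C4–C5 are then cut together: an intramolecular [5+2] of a 3‑oxidopyrylium (C8a, C8–O, C7, C6, C5 plus ring O) with a tethered (Z)‑alkenyl boronate (C3a=C4).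
3. Enabling feature: the C8 oxygen sits next to C8a, and C5 (of the C5=C6 alkene) lies three carbons further round the seven-membered ring. C8a and C5 are therefore the 2,6‑carbons of a pyrylium whose 3‑oxygen is the C8 oxygen, and the cyclopentane carbons C1–C3 are the three-atom tether from C8a to C3a.
4. Forward: an acyclic chain (two copper-catalysed carbomagnesiations of propargyl alcohol) is joined to furan; Achmatowicz oxidation gives the pyranone; one cycloaddition closes cyclopentane and cycloheptene together; two SmI2 C–O cleavages remove the bridge; esters last.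
5. Stereochemistry: C1 from Sharpless epoxidation (the only catalyst-set centre); C3a, C4 and the bridge relayed from C1 and the (Z)‑alkene in the cycloaddition; H‑8a by protonation on the face the bridge leaves; C8 by C1‑OH-directed hydride delivery.

Key step: step 12

**Step 1**
Reactants: 1 prop-2-yn-1-ol
Product: 3 (Z)-3-iodo-2-methylprop-2-en-1-ol, via alkenylmagnesium chelate 2 (not isolated)
Conditions: MeMgBr, CuI (cat.), THF, −10 °C → rt; then I2, −78 → 0 °C
Reagents that add atoms: methylmagnesium bromide C[Mg]Br; iodine II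
Why: Copper-catalysed anti-carbomagnesiation of the propargylic alkoxide puts methyl on the internal carbon and magnesium cis to CH2O in a five-membered chelate, and iodinolysis with retention should give the (Z)-iodide whose geometry later fixes the C3a/C4 relationship.

**Step 2**
Reactants: 3 (Z)-3-iodo-2-methylprop-2-en-1-ol
Product: 4 (Z)-3-bromo-1-iodo-2-methylprop-1-ene
Conditions: CBr4, PPh3, CH2Cl2, 0 °C
Reagents that add atoms: tetrabromomethane BrC(Br)(Br)Br
Why: Appel bromination converts the primary allylic alcohol into the bromide under neutral conditions without touching the alkenyl iodide or its geometry.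

**Step 3**
Reactants: 1 prop-2-yn-1-ol; 4 (Z)-3-bromo-1-iodo-2-methylprop-1-ene
Product: 6 (2Z,5Z)-6-iodo-5-methyl-2-(propan-2-yl)hexa-2,5-dien-1-ol, via alkenylmagnesium chelate 5 (not isolated)
Conditions: i-PrMgCl (2.1 equiv), CuI (15 mol %), THF, −10 °C → rt; then 4, −20 °C → rt
Reagents that add atoms: isopropylmagnesium chloride CC(C)[Mg]Cl
Why: The same anti-carbomagnesiation installs isopropyl on the future C1, and copper-mediated SN2 allylation of the alkenylmagnesium by the primary allylic bromide joins the halves; the new alkene geometry is immaterial because that carbon becomes C2‑H2.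

**Step 4**
Reactants: 6 (2Z,5Z)-6-iodo-5-methyl-2-(propan-2-yl)hexa-2,5-dien-1-ol
Product: 7 [(2R,3S)-3-[(2Z)-3-iodo-2-methylprop-2-en-1-yl]-2-(propan-2-yl)oxiran-2-yl]methanol
Conditions: Ti(Oi-Pr)4, D-(−)-diethyl tartrate, t-BuOOH, 4 Å MS, CH2Cl2, −20 °C
Reagents that add atoms: tert-butyl hydroperoxide CC(C)(C)OO
Why: Sharpless asymmetric epoxidation acts only on the allylic-alcohol alkene, and with the D-(−)-tartrate ligand oxygen is delivered to the face that makes the future C1 carbinol (R), whatever the alkene geometry.

**Step 5**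
Reactants: 7 epoxy alcohol
Product: 8 (2R,5Z)-6-iodo-5-methyl-2-(propan-2-yl)hex-5-ene-1,2-diol
Conditions: LiBH4, Ti(Oi-Pr)4, THF, 0 °C → rt
Reagents that add atoms: none
Why: Titanium-assisted hydride opening of the 2,3-epoxy alcohol occurs at the secondary C3 (C2 is fully substituted), so the tertiary C–O bond and its configuration are kept and the alkenyl iodide is spared.

**Step 6**
Reactants: 8 diol
Product: 9 (2R,5Z)-6-iodo-5-methyl-2-(propan-2-yl)-1,2-bis[(triethylsilyl)oxy]hex-5-ene
Conditions: TESOTf, 2,6-lutidine, CH2Cl2, −78 → 0 °C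
Reagents that add atoms: triethylsilyl triflate CC[Si](CC)(CC)OS(=O)(=O)C(F)(F)F
Why: The silyl triflate silylates both hydroxyls, including the hindered tertiary one, whose ether later stops this oxygen from trapping the pyranone or ylide as a bicyclic ketal.

**Step 7**
Reactants: 9 bis(triethylsilyl) ether
Product: 11 (2R,5Z)-6-iodo-5-methyl-2-(propan-2-yl)-2-[(triethylsilyl)oxy]hex-5-enal, via alkoxysulfonium chloride 10 (not isolated)
Conditions: (COCl)2, DMSO, CH2Cl2, −78 → −40 °C; then Et3N, −78 °C → rt
Reagents that add atoms: none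
Why: Under Swern conditions the activated sulfoxide cleaves only the unhindered primary triethylsilyl ether and oxidises it in place (selective oxidative desilylation), giving an aldehyde with no α-hydrogen that cannot enolise.

**Step 8**
Reactants: 11 aldehyde; 12 furan
Product: 14 (1RS,2R,5Z)-1-(furan-2-yl)-6-iodo-5-methyl-2-(propan-2-yl)-2-[(triethylsilyl)oxy]hex-5-en-1-ol, via 2-furyllithium 13 (not isolated)
Conditions: furan, n-BuLi, THF, 0 °C; then 11, −78 °C; aq NH4Cl at −78 °C
Reagents that add atoms: none
Why: 1,2-Addition of 2-furyllithium to the non-enolisable aldehyde gives the furyl carbinol; its new centre is left uncontrolled because it becomes sp2 in the ylide, the alkenyl iodide is inert to the furyl anion at −78 °C, and the cold quench avoids 1,2-silyl migration.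

**Step 9**
Reactants: 14 furyl carbinol
Product: 15 (1RS,2R,5Z)-1-(furan-2-yl)-5-methyl-2-(propan-2-yl)-6-(4,4,5,5-tetramethyl-1,3,2-dioxaborolan-2-yl)-2-[(triethylsilyl)oxy]hex-5-en-1-ol
Conditions: B2pin2, PdCl2(PPh3)2, PPh3, KOPh, toluene, 50 °C
Reagents that add atoms: bis(pinacolato)diboron CC1(C)OB(OC1(C)C)B1OC(C)(C)C(C)(C)O1
Why: Miyaura borylation of the alkenyl iodide proceeds with retention of the (Z)-geometry and gives a boronate that serves as an oxidant-tolerant, stereodefined stand-in for the C4 oxygen.

**Step 10**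
Reactants: 15 alkenyl boronate
Product: 16 6-hydroxy-2-[(3R,6Z)-2,6-dimethyl-7-(4,4,5,5-tetramethyl-1,3,2-dioxaborolan-2-yl)-3-[(triethylsilyl)oxy]hept-6-en-3-yl]-2H-pyran-3(6H)-one (anomer and C2 mixture)
Conditions: NBS (1.0 equiv), NaHCO3, NaOAc, THF/H2O 4:1, 0 °C
Reagents that add atoms: water O
Why: Achmatowicz oxidative ring expansion: the electron-rich furan is attacked far faster than the alkenyl boronate, and the enedione recloses through the secondary hydroxyl, whose oxygen becomes the ring oxygen and later the temporary bridge.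

**Step 11**
Reactants: 16 hydroxypyranone
Product: 17 6-acetoxy analogue of 16
Conditions: Ac2O, pyridine, DMAP (cat.), CH2Cl2, 0 °C
Reagents that add atoms: acetic anhydride CC(=O)OC(C)=O
Why: Acylation of the anomeric hemiacetal hydroxyl installs the leaving group needed for ylide formation.

**Step 12**
Reactants: 17 acetoxypyranone
Product: 19 oxygen-bridged tricyclic enone (5,8a-epoxy-hexahydroazulen-8-one bearing C1 OSiEt3/i-Pr, C3a CH3 and C4 Bpin), via 3-oxidopyrylium ylide 18 (not isolated)
Conditions: i-Pr2NEt, MeCN, 60 °C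
Reagents that add atoms: none
Why: The amine removes the C2–H of the pyranone and acetate leaves from C6, unmasking the aromatic 3-oxidopyrylium 18, whose five atoms C8a–C8(O−)–C7–C6–C5 add suprafacially across the tethered C3a=C4 alkene in a concerted, thermally allowed [5+2] (π4s + π2s) cycloaddition that dearomatises the pyrylium. The closest known reaction type is the intramolecular oxidopyrylium–alkene cycloaddition of 2-(pent-4-enyl)-3-oxidopyryliums. The cyclopentane closes through the C3a–C8a bond with the three-carbon tether C1–C2–C3 fused exo (syn to the oxygen bridge, the only geometry it can span), and the cycloheptene closes through the C4–C5 bond as the carbocycle of an 8-oxabicyclo[3.2.1]octenone, the former pyranone oxygen staying as a temporary 5,8a-bridge. C3a and C4 are set relative to each other by the (Z)-alkene geometry (boron cis to the tether, hence exo and trans to the endo C3a methyl); C5 and C8a are set by the bridge, which must lie on the face opposite the incoming alkene and so trans to the C3a methyl; the absolute sense of all four is set by the C1 centre. The step needs regiocontrol (fixed by tether length), exo-tether topology (fixed by strain) and π-facial selectivity, expected from allylic 1,3-strain at C1: the small silyloxy oxygen should take the in-plane position next to the C8 oxido oxygen and the isopropyl group the ring-oxygen side, while gem-disubstitution at C1 favours closure over ylide dimerisation.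

**Step 13**
Reactants: 19 tricyclic enone
Product: 20 C6-methyl C7=C8 trimethylsilyl enol ether of 19
Conditions: Me2CuLi, TMSCl, THF, −78 °C; Et3N quench
Reagents that add atoms: lithium dimethylcuprate [Li+].C[Cu-]C; chlorotrimethylsilane C[Si](C)(C)Cl
Why: Conjugate addition of the Gilman reagent from the exo face with in situ O-silylation brings in the C6 methyl and traps the enolate regiospecifically, so that plain furan can serve as the heteroarene; the new C6 centre is erased in the next step.

**Step 14**
Reactants: 20 silyl enol ether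
Product: 21 C6-methyl tricyclic enone
Conditions: Pd(OAc)2, MeCN, rt
Reagents that add atoms: none
Why: Saegusa–Ito oxidation (palladium enolate, β-hydride elimination of H-6) regenerates the enone, now carrying the C6 methyl.

**Step 15**
Reactants: 21 methyl enone
Product: 22 C4 exo-alcohol of the tricyclic enone
Conditions: NaBO3·4H2O, THF/H2O, rt
Reagents that add atoms: sodium perborate [Na+].[O-]OB=O
Why: Perborate oxidation of the secondary alkyl boronate goes by 1,2-migration of carbon from boron to oxygen with retention, so the hydroxyl should be exo (cis to the bridge, trans to the C3a methyl), while the β,β-disubstituted enone resists nucleophilic epoxidation.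

**Step 16**
Reactants: 22 C4 alcohol; 23 angelic acid
Product: 25 C4 angelate of the tricyclic enone, via angelic 2,4,6-trichlorobenzoic anhydride 24 (not isolated)
Conditions: 23, 2,4,6-trichlorobenzoyl chloride, Et3N, toluene, rt; then 22, 80 °C (no DMAP)
Reagents that add atoms: none
Why: Yamaguchi-type acylation with the preformed mixed anhydride in hot toluene without a nucleophilic catalyst is the established way to esterify hindered alcohols with angelic acid without (Z)→(E) isomerisation to the tiglate.

**Step 17**
Reactants: 25 angelate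
Product: 27 trans-fused C5-acetoxy C6=C7 enone (bridge opened, H-8a trans to the C3a methyl), via C5-hydroxy enone samarium alkoxide 26 (not isolated)
Conditions: SmI2 (2.5 equiv), MeOH (2 equiv), THF, −78 °C; then Ac2O, DMAP, pyridine, −78 → 0 °C
Reagents that add atoms: acetic anhydride CC(=O)OC(C)=O
Why: SmI2 reduces the C8 carbonyl to a ketyl that expels the α-oxygen at C8a (reductive α-alkoxy ketone cleavage); the samarium enolate should be protonated at C8a on the face the oxygen has just left, by the samarium-bound alkoxide/methanol still held over it, giving the trans fusion, and the C5 alkoxide is acetylated in the flask before the neighbouring angelate can migrate.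

**Step 18**
Reactants: 27 γ-acetoxy enone
Product: 28 C5=C6 alkene C8 ketone (1-O-triethylsilyl ether)
Conditions: SmI2 (2.5 equiv), THF/MeOH, −78 °C
Reagents that add atoms: none
Why: Two-electron reduction of the γ-acetoxy enone expels acetate from C5 (vinylogous reductive elimination), and kinetic α-protonation of the samarium dienolate at C7 leaves the deconjugated C5=C6 alkene of the target.

**Step 19**
Reactants: 28 silyl ether
Product: 29 C1 tertiary alcohol C8 ketone
Conditions: HF·pyridine, pyridine, THF, 0 °C → rt
Reagents that add atoms: none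
Why: Buffered HF·pyridine cleaves the tertiary silyl ether without base, so the β,γ-enone is not conjugated and the angelate is untouched; the freed C1 hydroxyl directs the next step.

**Step 20**
Reactants: 29 β-hydroxy ketone
Product: 30 (1R,3aS,4R,8S,8aS)-1,8-dihydroxy-3a,6-dimethyl-1-(propan-2-yl)-1,2,3,3a,4,7,8,8a-octahydroazulen-4-yl (2Z)-2-methylbut-2-enoate
Conditions: Me4NBH(OAc)3, MeCN/AcOH 1:1, −30 → −20 °C
Reagents that add atoms: none
Why: Evans–Saksena reduction: the borohydride exchanges onto the C1 oxygen and delivers hydride to the C8 carbonyl from that face, which should give the 1,3-anti diol with the C8 hydroxyl cis to H-8a, and the mildly acidic medium leaves the β,γ-alkene in place.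

**Step 21**
Reactants: 30 diol; 31 4-methoxybenzoyl chloride
Product: 32 CNP0168729.1, (1R,3aS,4R,8S,8aS)-1-hydroxy-8-[(4-methoxybenzoyl)oxy]-3a,6-dimethyl-1-(propan-2-yl)-1,2,3,3a,4,7,8,8a-octahydroazulen-4-yl (2Z)-2-methylbut-2-enoate
Conditions: Et3N, DMAP, CH2Cl2, 0 °C → rt
Reagents that add atoms: none
Why: DMAP-catalysed acylation should occur only at the secondary C8 hydroxyl, the tertiary C1 hydroxyl being too hindered to react.

**Compound list**

1 | prop-2-yn-1-ol | C#CCO | starting material
2 | bromomagnesium (Z)-3-(bromomagnesio)-2-methylprop-2-en-1-olate | Br[Mg]OC/C(C)=C\[Mg]Br | intermediate (not isolated)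
3 | (Z)-3-iodo-2-methylprop-2-en-1-ol | OC/C(C)=C\I | intermediate
4 | (Z)-3-bromo-1-iodo-2-methylprop-1-ene | BrC/C(C)=C\I | intermediate
5 | chloromagnesium (Z)-3-(chloromagnesio)-2-(propan-2-yl)prop-2-en-1-olate | Cl[Mg]OC/C(C(C)C)=C\[Mg]Cl | intermediate (not isolated)
6 | (2Z,5Z)-6-iodo-5-methyl-2-(propan-2-yl)hexa-2,5-dien-1-ol | OC/C(C(C)C)=C\C/C(C)=C\I | intermediate
7 | [(2R,3S)-3-[(2Z)-3-iodo-2-methylprop-2-en-1-yl]-2-(propan-2-yl)oxiran-2-yl]methanol | OC[C@@]1(C(C)C)O[C@H]1C/C(C)=C\I | intermediate
8 | (2R,5Z)-6-iodo-5-methyl-2-(propan-2-yl)hex-5-ene-1,2-diol | I/C=C(C)\CC[C@@](CO)(O)C(C)C | intermediate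
9 | bis(triethylsilyl) ether of 8 | I/C=C(C)\CC[C@@](CO[Si](CC)(CC)CC)(O[Si](CC)(CC)CC)C(C)C | intermediate
10 | dimethyl(alkoxy)sulfonium chloride of the primary alcohol | I/C=C(C)\CC[C@@](CO[S+](C)C)(O[Si](CC)(CC)CC)C(C)C.[Cl-] | intermediate (not isolated)
11 | (2R,5Z)-6-iodo-5-methyl-2-(propan-2-yl)-2-[(triethylsilyl)oxy]hex-5-enal | I/C=C(C)\CC[C@@](C=O)(O[Si](CC)(CC)CC)C(C)C | intermediate
12 | furan | c1ccoc1 | starting material
13 | 2-furyllithium | [Li]c1ccco1 | intermediate (not isolated)
14 | (1RS,2R,5Z)-1-(furan-2-yl)-6-iodo-5-methyl-2-(propan-2-yl)-2-[(triethylsilyl)oxy]hex-5-en-1-ol | I/C=C(C)\CC[C@@](C(O)c1ccco1)(O[Si](CC)(CC)CC)C(C)C | intermediate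
15 | (Z)-alkenyl pinacolboronate corresponding to 14 | CC1(C)OB(/C=C(C)\CC[C@@](C(O)c2ccco2)(O[Si](CC)(CC)CC)C(C)C)OC1(C)C | intermediate
16 | 6-hydroxy-2H-pyran-3(6H)-one with the (3R,6Z) side chain at C2 | CC1(C)OB(/C=C(C)\CC[C@@](C2OC(O)C=CC2=O)(O[Si](CC)(CC)CC)C(C)C)OC1(C)C | intermediate
17 | 6-acetoxy-2H-pyran-3(6H)-one analogue of 16 | CC1(C)OB(/C=C(C)\CC[C@@](C2OC(OC(C)=O)C=CC2=O)(O[Si](CC)(CC)CC)C(C)C)OC1(C)C | intermediate
18 | 2-substituted 3-oxidopyrylium ylide | CC1(C)OB(/C=C(C)\CC[C@@](c2[o+]cccc2[O-])(O[Si](CC)(CC)CC)C(C)C)OC1(C)C | intermediate (not isolated)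
19 | 5,8a-epoxy-bridged hexahydroazulen-8-one; C1 (R) with OSiEt3 anti to the bridge, C3a methyl anti to the bridge, C4 Bpin exo (syn to the bridge), C6=C7 enone | CC(C)[C@]1(O[Si](CC)(CC)CC)CC[C@]2(C)[C@H](B3OC(C)(C)C(C)(C)O3)[C@H]4C=CC(=O)[C@@]12O4 | intermediate
20 | C6-methyl C7=C8 trimethylsilyl enol ether of 19 (C6 epimers) | CC(C)[C@]1(O[Si](CC)(CC)CC)CC[C@]2(C)[C@H](B3OC(C)(C)C(C)(C)O3)[C@H]4C(C)C=C(O[Si](C)(C)C)[C@@]12O4 | intermediate
21 | C6-methyl analogue of 19 | CC(C)[C@]1(O[Si](CC)(CC)CC)CC[C@]2(C)[C@H](B3OC(C)(C)C(C)(C)O3)[C@H]4C(C)=CC(=O)[C@@]12O4 | intermediate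
22 | C4 exo-alcohol of 21 | CC(C)[C@]1(O[Si](CC)(CC)CC)CC[C@]2(C)[C@H](O)[C@H]4C(C)=CC(=O)[C@@]12O4 | intermediate
23 | angelic acid, (Z)-2-methylbut-2-enoic acid | C/C=C(/C)C(=O)O | starting material
24 | angelic 2,4,6-trichlorobenzoic anhydride | C/C=C(/C)C(=O)OC(=O)c1c(Cl)cc(Cl)cc1Cl | intermediate (not isolated)
25 | C4 angelate of 22 | CC(C)[C@]1(O[Si](CC)(CC)CC)CC[C@]2(C)[C@H](OC(=O)/C(C)=C\C)[C@H]4C(C)=CC(=O)[C@@]12O4 | intermediate
26 | trans-fused C5-hydroxy C6=C7 enone, as its samarium(III) alkoxide | C/C=C(/C)C(=O)O[C@@H]1[C@H](O)C(C)=CC(=O)[C@@H]2[C@]1(C)CC[C@@]2(O[Si](CC)(CC)CC)C(C)C | intermediate (not isolated)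
27 | C5 acetate of 26 (C5 OAc cis to C4 OAng, H-8a trans to C3a CH3) | C/C=C(/C)C(=O)O[C@@H]1[C@H](OC(C)=O)C(C)=CC(=O)[C@@H]2[C@]1(C)CC[C@@]2(O[Si](CC)(CC)CC)C(C)C | intermediate
28 | C5=C6 alkene C8 ketone, 1-O-triethylsilyl ether, ring centres as in the target | C/C=C(/C)C(=O)O[C@@H]1C=C(C)CC(=O)[C@@H]2[C@]1(C)CC[C@@]2(O[Si](CC)(CC)CC)C(C)C | intermediate
29 | 1-hydroxy-8-oxo analogue of 28 | C/C=C(/C)C(=O)O[C@@H]1C=C(C)CC(=O)[C@@H]2[C@]1(C)CC[C@@]2(O)C(C)C | intermediate
30 | (1R,3aS,4R,8S,8aS)-1,8-dihydroxy-3a,6-dimethyl-1-(propan-2-yl)-1,2,3,3a,4,7,8,8a-octahydroazulen-4-yl (2Z)-2-methylbut-2-enoate | C/C=C(/C)C(=O)O[C@@H]1C=C(C)C[C@H](O)[C@@H]2[C@]1(C)CC[C@@]2(O)C(C)C | intermediate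
31 | 4-methoxybenzoyl chloride | COc1ccc(cc1)C(Cl)=O | starting material
32 | CNP0168729.1, the C8 4-methoxybenzoate of 30 | C/C=C(/C)C(=O)O[C@@H]1C=C(C)C[C@H](OC(=O)c2ccc(OC)cc2)[C@@H]2[C@]1(C)CC[C@@]2(O)C(C)C | target

**Totals**

Total steps: 21. Longest linear sequence: 21 steps (prop-2-yn-1-ol through 3, 4, 6 and on to 32).

**Steps most likely to fail**

1. Step 12. The silyloxy and isopropyl groups at C1 may compete for the in-plane position beside the oxido oxygen, giving poor π-facial discrimination, and the closure builds three contiguous fully substituted carbons, so ylide dimerisation may outrun it. Fallback, from 16 back to 19: replace substrate control by catalyst control. The hemiacetal 16 is acylated with 4-(methylsulfanyl)benzoyl chloride (Et3N, DMAP) to the 6-aroyloxypyranone F1, the substrate class of the amine/thiourea dual-catalytic enantioselective intramolecular oxidopyrylium cycloaddition. With the chiral primary aminothiourea enantiomer matched to the desired face, an achiral thiourea and AcOH in toluene at 40 °C, the cycloaddition should return to 19.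

2. Step 17. The samarium enolate may be protonated from the face carrying the C3a methyl and the silyloxy group, giving the cis-fused ketone; the angelate may also migrate to the C5 alkoxide before acetylation. Fallback, from 25 back to 27: move C8a from kinetic to thermodynamic control. The cis-fused acetate F2 is isolated and equilibrated through its cross-conjugated dienol with camphorsulfonic acid in CH2Cl2. Acid is chosen because base would deprotonate C5 and expel the angelate. The equilibrium should favour 27, where the C8 carbonyl is anti to the isopropyl group on the cyclopentane.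

3. Step 16. The neopentyl-type C4 hydroxyl may not acylate, or forcing conditions may isomerise the angeloyl group to the tiglate. Fallback, from 22 back to 25: build the (Z)-alkene after the ester bond. Alcohol 22 is acylated with 2-[bis(2,2,2-trifluoroethoxy)phosphoryl]propanoyl chloride (pyridine, CH2Cl2) to the phosphonate ester F3. Still–Gennari olefination with acetaldehyde (KHMDS, 18-crown-6, THF, −78 °C) then forms the (Z)-2-methylbut-2-enoate 25.

**Further compounds**

F1 | step 12 | 6-[4-(methylsulfanyl)benzoyloxy] analogue of 17 | CC1(C)OB(/C=C(C)\CC[C@@](C2OC(OC(=O)c3ccc(SC)cc3)C=CC2=O)(O[Si](CC)(CC)CC)C(C)C)OC1(C)C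
F2 | step 17 | C8a epimer (cis-fused) of 27 | C/C=C(/C)C(=O)O[C@@H]1[C@H](OC(C)=O)C(C)=CC(=O)[C@H]2[C@]1(C)CC[C@@]2(O[Si](CC)(CC)CC)C(C)C
F3 | step 16 | C4 2-[bis(2,2,2-trifluoroethoxy)phosphoryl]propanoate of 22 | CC(C)[C@]1(O[Si](CC)(CC)CC)CC[C@]2(C)[C@H](OC(=O)C(C)P(=O)(OCC(F)(F)F)OCC(F)(F)F)[C@H]4C(C)=CC(=O)[C@@]12O4
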